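**Retrosynthetic overview**
1. Target 34 ⇒ 12-membered β-keto lactone 32: a Dieckmann ring contraction closes the tetronate and turns the lactone into the 11-membered carbocycle; the silyl ethers fall in the same pot.
2. 32 ⇒ ester 31 by Z-selective ring-closing metathesis of two allyl groups.
3. 31 ⇒ key C–O bond: the lactone O–C(=O) bond of the future tetronate, made by trapping decalin acylketene 30 (from tert-butyl β-keto ester 29) with the hindered tertiary α-hydroxy ester 9.
4. 9 ⇒ enantioselective exo Diels–Alder of triene 5 with methyl 2-acetoxyacrylate 7 (new method); 29 ⇒ intramolecular Diels–Alder of tetraenal 26, whose stereotriad comes from an anti vinylogous aldol and a 1,3-syn reduction.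
5. Ring order: cyclohexene (fragment A) and trans-decalin (fragment B) in parallel → ester union → 12-membered lactone → spirotetronate with 11-membered carbocycle.

Assumption: the target is the enol tautomer and enantiomer drawn; the chiral catalyst of step 6 is used as the enantiomer that delivers the stated face, as checked in a first run; for that of step 12 the enantiomer named is the one expected to deliver the stated face, and its antipode is used if a first run shows the opposite sense.

**Fragment A (cyclohexene)**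

Step 1
Reactants: 1 (2E)-2-methylpent-2-enal
Product: 2 ethyl (2E,4E)-2,4-dimethylhepta-2,4-dienoate
Conditions: Ph3P=C(Me)CO2Et (1.2 equiv), toluene, 100 °C
Reagents that add atoms: ethyl 2-(triphenylphosphoranylidene)propanoate, CCOC(=O)C(C)=P(c1ccccc1)(c1ccccc1)c1ccccc1
Why: Wittig olefination with a stabilised ylide gives the (E)-trisubstituted enoate and leaves the (E)-alkene of 1 untouched.

Step 2
Reactants: 2 ethyl (2E,4E)-2,4-dimethylhepta-2,4-dienoate
Product: 3 (2E,4E)-2,4-dimethylhepta-2,4-dien-1-ol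
Conditions: iBu2AlH (2.3 equiv), CH2Cl2, −78 °C; aq. potassium sodium tartrate
Reagents that add atoms: none
Why: 1,2-reduction of the conjugated ester by an aluminium hydride gives the allylic alcohol without touching the diene.

Step 3
Reactants: 3 (2E,4E)-2,4-dimethylhepta-2,4-dien-1-ol
Product: 4 (2E,4E)-1-bromo-2,4-dimethylhepta-2,4-diene
Conditions: PBr3 (0.4 equiv), Et2O, −10 °C
Reagents that add atoms: phosphorus tribromide, BrP(Br)Br
Why: bromination of a primary allylic alcohol through its phosphite ester at low temperature keeps both alkene geometries.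

Step 4
Reactants: 4 (2E,4E)-1-bromo-2,4-dimethylhepta-2,4-diene
Product: 5 (4E,6E)-4,6-dimethylnona-1,4,6-triene
Conditions: CH2=CHMgBr (1.5 equiv), CuI (5 mol %), THF, −30 → 0 °C
Reagents that add atoms: vinylmagnesium bromide, C=C[Mg]Br
Why: copper-catalysed allyl–vinyl cross-coupling at the primary carbon gives the skipped triene with the diene geometry intact.

Step 5
Reactants: 6 methyl pyruvate
Product: 7 methyl 2-(acetyloxy)prop-2-enoate
Conditions: Ac2O (2 equiv), TsOH·H2O (2 mol %), hydroquinone (trace), 130 °C, AcOH distilled off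
Reagents that add atoms: acetic anhydride, CC(=O)OC(C)=O
Why: acid-catalysed enol acetylation of the α-keto ester, driven by removal of acetic acid.

Step 6
Reactants: 5 (4E,6E)-4,6-dimethylnona-1,4,6-triene (1.5 equiv); 7 methyl 2-(acetyloxy)prop-2-enoate
Product: 8 methyl (1S,2R,5R)-1-(acetyloxy)-5-ethyl-2,4-dimethyl-2-(prop-2-en-1-yl)cyclohex-3-ene-1-carboxylate
Conditions: B-(o-tolyl) oxazaborolidine of α,α-diphenylprolinol (20 mol %, the enantiomer that gives the 1S,2R,5R adduct), AlBr3 (16 mol %), CH2Cl2, −40 → −20 °C, 48 h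
Reagents that add atoms: none
Why: Proposed new method: the AlBr3-activated oxazaborolidine binds the ester carbonyl of 7 and screens one face, so the diene adds to the Si face at C2 of the acrylate (O > CO2Me > CH2 counter-clockwise seen from the diene); the ethyl-bearing diene terminus has the larger HOMO coefficient and bonds to the CH2, and the inside methyl at the other terminus clashes with the complexed ester in the endo mode, so the ester goes exo and the ethyl centre and both quaternary centres are set in one Diels–Alder step; the closest known reactions are oxazaborolidinium-catalysed Diels–Alder reactions of acrylates and α-substituted acroleins and MeAlCl2-promoted exo cycloadditions of (Z)-substituted dienes, none shown for an α-acyloxyacrylate with a 1,1-disubstituted diene terminus.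

Step 7
Reactants: 8 methyl (1S,2R,5R)-1-(acetyloxy)-5-ethyl-2,4-dimethyl-2-(prop-2-en-1-yl)cyclohex-3-ene-1-carboxylate
Product: 9 methyl (1S,2R,5R)-5-ethyl-1-hydroxy-2,4-dimethyl-2-(prop-2-en-1-yl)cyclohex-3-ene-1-carboxylate
Conditions: K2CO3 (0.2 equiv), MeOH, 25 °C
Reagents that add atoms: none
Why: base-catalysed transesterification removes the activated α-acyloxy acetate and leaves the hindered methyl ester and all stereocentres unchanged.

**Fragment B (decalin)**

Step 8
Reactants: 10 1-(2,4-dinitrophenyl)pyridin-1-ium chloride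
Product: 12 (2E,4E)-5-(dimethylamino)penta-2,4-dienal, via vinamidinium chloride 11 (not isolated)
Conditions: Me2NH (40% aq., 2.5 equiv), EtOH, 0 → 25 °C; then 2 M NaOH, 25 °C
Reagents that add atoms: dimethylamine, CNC; sodium hydroxide, [Na+].[OH-]
Why: Zincke ring opening of the activated pyridinium by the secondary amine and hydrolysis of one iminium end give the all-(E) aminodienal.

Step 9
Reactants: 12 (2E,4E)-5-(dimethylamino)penta-2,4-dienal
Product: 14 (2E,4E)-octa-2,4,7-trienal, via bromomagnesium aminotrienolate 13 (not isolated)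
Conditions: CH2=CHCH2MgBr (1.2 equiv), THF, −78 °C; then 1 M HCl, 0 °C, 10 min
Reagents that add atoms: allylmagnesium bromide, C=CC[Mg]Br
Why: 1,2-addition to the vinylogous formamide, then acid-induced loss of water and iminium hydrolysis (vinylogous formylation of a Grignard reagent), gives the (2E,4E)-dienal directly; the brief cold acidic work-up avoids conjugation of the skipped alkene.

Step 10
Reactants: 15 2,2,6-trimethyl-4H-1,3-dioxin-4-one
Product: 16 6-ethyl-2,2-dimethyl-4H-1,3-dioxin-4-one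
Conditions: LiN(iPr)2 (1.1 equiv), DMPU, THF, −78 °C; MeI
Reagents that add atoms: iodomethane, CI
Why: γ-alkylation of the extended lithium dienolate of the dioxinone.

Step 11
Reactants: 16 6-ethyl-2,2-dimethyl-4H-1,3-dioxin-4-one
Product: 17 tert-butyl{[(6Z)-6-ethylidene-2,2-dimethyl-6H-1,3-dioxin-4-yl]oxy}dimethylsilane
Conditions: LiN(iPr)2 (1.1 equiv), THF, −78 °C; tBuMe2SiCl
Reagents that add atoms: tert-butyl(chloro)dimethylsilane, CC(C)(C)[Si](C)(C)Cl
Why: O-silylation of the lithium dienolate gives the silyl dienol ether needed for the vinylogous aldol.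

Step 12
Reactants: 14 (2E,4E)-octa-2,4,7-trienal; 17 silyl dienol ether (1.2 equiv)
Product: 19 6-[(2R,3R,4E,6E)-3-hydroxydeca-4,6,9-trien-2-yl]-2,2-dimethyl-4H-1,3-dioxin-4-one, via trichlorosilyl ether 18 (not isolated)
Conditions: SiCl4 (1.2 equiv), (S,S)-bisphosphoramide [pentane-1,5-diyl-bridged bis(N-methyl-BINAM phosphoramide)] (5 mol %), CH2Cl2, −78 °C; aq. NaHCO3
Reagents that add atoms: none
Why: Lewis-base-activated SiCl4 vinylogous Mukaiyama aldol: γ-attack through an open transition state gives the anti methyl/hydroxyl pair, and the chiral phosphoramide-bound silicon cation directs attack to the Si face of the aldehyde, which sets both centres.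

Step 13
Reactants: 19 hydroxy dioxinone
Product: 20 methyl (4R,5R,6E,8E)-5-hydroxy-4-methyl-3-oxododeca-6,8,11-trienoate
Conditions: K2CO3 (0.2 equiv), MeOH, 0 °C
Reagents that add atoms: methanol, CO
Why: methanolysis of the dioxinone releases acetone and the β-keto ester; the cold, weakly basic medium avoids lactonisation, retro-aldol and epimerisation of the α-methyl centre.

Step 14
Reactants: 20 methyl (4R,5R,6E,8E)-5-hydroxy-4-methyl-3-oxododeca-6,8,11-trienoate
Product: 22 methyl (3S,4S,5R,6E,8E)-3,5-dihydroxy-4-methyldodeca-6,8,11-trienoate, via diethylboron chelate 21 (not isolated)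
Conditions: Et2BOMe (1.1 equiv), THF/MeOH 4:1, −78 °C; NaBH4; MeOH co-evaporation
Reagents that add atoms: none
Why: Narasaka–Prasad reduction: axial hydride delivery to the six-membered boron chelate gives the 1,3-syn diol and sets the new carbinol centre anti to the methyl group.

Step 15
Reactants: 22 syn-diol ester
Product: 23 methyl (3S,4S,5R,6E,8E)-4-methyl-3,5-bis[(triethylsilyl)oxy]dodeca-6,8,11-trienoate
Conditions: Et3SiOTf (2.5 equiv), 2,6-lutidine, CH2Cl2, −78 → 0 °C
Reagents that add atoms: triethylsilyl trifluoromethanesulfonate, CC[Si](CC)(CC)OS(=O)(=O)C(F)(F)F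
Why: silylation of both secondary alcohols as separate, non-cyclic ethers lets each oxygen sit equatorial in the later cycloaddition.

Step 16
Reactants: 23 bis-silyl ester
Product: 25 (3S,4S,5R,6E,8E)-4-methyl-3,5-bis[(triethylsilyl)oxy]dodeca-6,8,11-trienal, via aluminium hemiacetal 24 (not isolated)
Conditions: iBu2AlH (1.1 equiv), CH2Cl2, −78 °C; aq. potassium sodium tartrate
Reagents that add atoms: none
Why: partial reduction of the ester stops at the tetrahedral aluminium hemiacetal at −78 °C, which gives the aldehyde on work-up.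

Step 17
Reactants: 25 β-silyloxy aldehyde
Product: 26 (2E,5S,6S,7R,8E,10E)-2,6-dimethyl-5,7-bis[(triethylsilyl)oxy]tetradeca-2,8,10,13-tetraenal
Conditions: Ph3P=C(Me)CHO (2 equiv), toluene, 95 °C
Reagents that add atoms: 2-(triphenylphosphoranylidene)propanal, CC(C=O)=P(c1ccccc1)(c1ccccc1)c1ccccc1
Why: Wittig olefination with the stabilised formyl ylide gives the (E)-2-methyl enal dienophile under neutral conditions.

Step 18
Reactants: 26 tetraenal
Product: 27 (1R,2R,4aS,5R,6S,7S,8aR)-1,6-dimethyl-2-(prop-2-en-1-yl)-5,7-bis[(triethylsilyl)oxy]-1,2,4a,5,6,7,8,8a-octahydronaphthalene-1-carbaldehyde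
Conditions: Me2AlCl (1.1 equiv), CH2Cl2, −78 → −30 °C; aq. NaHCO3
Reagents that add atoms: none
Why: Lewis-acid-promoted intramolecular Diels–Alder of the (E,E,E)-trienal through the endo-formyl transition state with a chair tether (both silyloxy groups equatorial, methyl axial, which avoids a 1,3-diaxial pair of silyloxy groups) gives the trans-decalin and sets C1, C2, C4a and C8a relative to the stereotriad.

Step 19
Reactants: 27 decalin aldehyde
Product: 28 tert-butyl 3-hydroxy-3-[(1R,2R,4aS,5R,6S,7S,8aR)-1,6-dimethyl-2-(prop-2-en-1-yl)-5,7-bis[(triethylsilyl)oxy]-1,2,4a,5,6,7,8,8a-octahydronaphthalen-1-yl]propanoate (both carbinol epimers)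
Conditions: CH3CO2tBu, LiN(iPr)2 (1.5 equiv each), THF, −78 °C; then 27; aq. NH4Cl
Reagents that add atoms: tert-butyl acetate, CC(=O)OC(C)(C)C
Why: aldol addition of a small lithium ester enolate to the hindered, non-enolisable aldehyde; the carbinol configuration does not matter because it is oxidised next.

Step 20
Reactants: 28 β-hydroxy ester
Product: 29 tert-butyl 3-[(1R,2R,4aS,5R,6S,7S,8aR)-1,6-dimethyl-2-(prop-2-en-1-yl)-5,7-bis[(triethylsilyl)oxy]-1,2,4a,5,6,7,8,8a-octahydronaphthalen-1-yl]-3-oxopropanoate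
Conditions: Dess–Martin periodinane (1.5 equiv), pyridine, CH2Cl2, 0 → 25 °C
Reagents that add atoms: none
Why: Dess–Martin oxidation gives the β-keto ester under buffered conditions that spare the silyl ethers and alkenes.

**Union and endgame**

Step 21
Reactants: 29 decalin tert-butyl β-keto ester; 9 tertiary hydroxy ester (1.5 equiv)
Product: 31 methyl (1S,2R,5R)-5-ethyl-2,4-dimethyl-2-(prop-2-en-1-yl)-1-({3-oxo-3-[(1R,2R,4aS,5R,6S,7S,8aR)-1,6-dimethyl-2-(prop-2-en-1-yl)-5,7-bis[(triethylsilyl)oxy]-1,2,4a,5,6,7,8,8a-octahydronaphthalen-1-yl]propanoyl}oxy)cyclohex-3-ene-1-carboxylate, via acylketene 30 (not isolated)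
Conditions: toluene (0.1 M), 110 °C, 4 Å molecular sieves in the condensate return
Reagents that add atoms: none
Why: thermal loss of tert-butanol from the enol of the tert-butyl β-keto ester gives acylketene 30, which the tertiary alcohol traps by a pseudopericyclic addition without a crowded tetrahedral intermediate (acylketene esterification), so the lactone C–O bond forms at a centre that resists ordinary acylation; no stereocentre is touched and 110 °C is well below Cope rearrangement of the 1,5-dienes.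

Step 22
Reactants: 31 bis-allyl β-keto ester
Product: 32 12-membered (Z)-β-keto macrolactone (ring-closed 31; methyl ester and both triethylsilyl ethers retained)
Conditions: Ru(κ2-O2NO)(=CH-C6H4-2-OiPr)[C,C-chelating 1-(adamantane-1,2-diyl)-3-(2,6-iPr2C6H3)imidazolin-2-ylidene] (7.5 mol %), ClCH2CH2Cl, 3 mM, 45 °C, static vacuum
Reagents that add atoms: none
Why: Z-selective ring-closing metathesis: the cyclometalated ruthenium alkylidene forms side-bound metallacyclobutanes with both substituents turned away from the N-aryl group, so the (Z)-alkene forms kinetically, and only the two monosubstituted allyl alkenes react.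

Step 23
Reactants: 32 (Z)-β-keto macrolactone
Product: 34 CNP0259772.1 (target), via bis-silyl tetronate 33 (not isolated)
Conditions: Bu4NF (6 equiv), THF, 0 → 25 °C; 1 M HCl work-up
Reagents that add atoms: none
Why: fluoride-promoted Dieckmann cyclisation: the β-keto ester enolate attacks the neighbouring methyl ester through a five-membered transition state, contracting the 12-membered lactone to the spirotetronate and 11-membered carbocycle, and the same fluoride cleaves both triethylsilyl ethers; no stereocentre is affected.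

**Compound list**
1 | (2E)-2-methylpent-2-enal | CC/C=C(\C)C=O | starting material
2 | ethyl (2E,4E)-2,4-dimethylhepta-2,4-dienoate | CC/C=C(\C)/C=C(\C)C(=O)OCC | intermediate
3 | (2E,4E)-2,4-dimethylhepta-2,4-dien-1-ol | CC/C=C(\C)/C=C(\C)CO | intermediate
4 | (2E,4E)-1-bromo-2,4-dimethylhepta-2,4-diene | CC/C=C(\C)/C=C(\C)CBr | intermediate
5 | (4E,6E)-4,6-dimethylnona-1,4,6-triene | CC/C=C(\C)/C=C(\C)CC=C | intermediate
6 | methyl pyruvate (methyl 2-oxopropanoate) | CC(=O)C(=O)OC | starting material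
7 | methyl 2-(acetyloxy)prop-2-enoate | C=C(OC(C)=O)C(=O)OC | intermediate
8 | methyl (1S,2R,5R)-1-(acetyloxy)-5-ethyl-2,4-dimethyl-2-(prop-2-en-1-yl)cyclohex-3-ene-1-carboxylate | CC[C@@H]1C[C@@](OC(C)=O)(C(=O)OC)[C@](C)(CC=C)C=C1C | intermediate
9 | methyl (1S,2R,5R)-5-ethyl-1-hydroxy-2,4-dimethyl-2-(prop-2-en-1-yl)cyclohex-3-ene-1-carboxylate | CC[C@@H]1C[C@@](O)(C(=O)OC)[C@](C)(CC=C)C=C1C | intermediate
10 | 1-(2,4-dinitrophenyl)pyridin-1-ium chloride | O=[N+]([O-])c1ccc([n+]2ccccc2)c(c1)[N+](=O)[O-].[Cl-] | starting material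
11 | N-[(2E,4E)-5-(dimethylamino)penta-2,4-dien-1-ylidene]-N-methylmethanaminium chloride | CN(C)/C=C/C=C/C=[N+](C)C.[Cl-] | intermediate (not isolated)
12 | (2E,4E)-5-(dimethylamino)penta-2,4-dienal | CN(C)/C=C/C=C/C=O | intermediate
13 | bromomagnesium (1E,3E)-1-(dimethylamino)octa-1,3,7-trien-5-olate | CN(C)/C=C/C=C/C(CC=C)O[Mg]Br | intermediate (not isolated)
14 | (2E,4E)-octa-2,4,7-trienal | C=CC/C=C/C=C/C=O | intermediate
15 | 2,2,6-trimethyl-4H-1,3-dioxin-4-one | CC1=CC(=O)OC(C)(C)O1 | starting material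
16 | 6-ethyl-2,2-dimethyl-4H-1,3-dioxin-4-one | CCC1=CC(=O)OC(C)(C)O1 | intermediate
17 | tert-butyl{[(6Z)-6-ethylidene-2,2-dimethyl-6H-1,3-dioxin-4-yl]oxy}dimethylsilane | C/C=C1\OC(C)(C)OC(O[Si](C)(C)C(C)(C)C)=C1 | intermediate
18 | trichlorosilyl ether of 19: 2,2-dimethyl-6-{(2R,3R,4E,6E)-3-[(trichlorosilyl)oxy]deca-4,6,9-trien-2-yl}-4H-1,3-dioxin-4-one | CC1(C)OC(=O)C=C(O1)[C@H](C)[C@H](O[Si](Cl)(Cl)Cl)/C=C/C=C/CC=C | intermediate (not isolated)
19 | 6-[(2R,3R,4E,6E)-3-hydroxydeca-4,6,9-trien-2-yl]-2,2-dimethyl-4H-1,3-dioxin-4-one | CC1(C)OC(=O)C=C(O1)[C@H](C)[C@H](O)/C=C/C=C/CC=C | intermediate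
20 | methyl (4R,5R,6E,8E)-5-hydroxy-4-methyl-3-oxododeca-6,8,11-trienoate | COC(=O)CC(=O)[C@H](C)[C@H](O)/C=C/C=C/CC=C | intermediate
21 | methyl (4R,5R,6E,8E)-5-[(diethylboranyl)oxy]-4-methyl-3-oxododeca-6,8,11-trienoate (boron chelate) | COC(=O)CC(=O)[C@H](C)[C@H](OB(CC)CC)/C=C/C=C/CC=C | intermediate (not isolated)
22 | methyl (3S,4S,5R,6E,8E)-3,5-dihydroxy-4-methyldodeca-6,8,11-trienoate | COC(=O)C[C@H](O)[C@H](C)[C@H](O)/C=C/C=C/CC=C | intermediate
23 | methyl (3S,4S,5R,6E,8E)-4-methyl-3,5-bis[(triethylsilyl)oxy]dodeca-6,8,11-trienoate | COC(=O)C[C@H](O[Si](CC)(CC)CC)[C@H](C)[C@H](O[Si](CC)(CC)CC)/C=C/C=C/CC=C | intermediate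
24 | diisobutylaluminium methyl hemiacetal of 25 | COC(O[Al](CC(C)C)CC(C)C)C[C@H](O[Si](CC)(CC)CC)[C@H](C)[C@H](O[Si](CC)(CC)CC)/C=C/C=C/CC=C | intermediate (not isolated)
25 | (3S,4S,5R,6E,8E)-4-methyl-3,5-bis[(triethylsilyl)oxy]dodeca-6,8,11-trienal | O=CC[C@H](O[Si](CC)(CC)CC)[C@H](C)[C@H](O[Si](CC)(CC)CC)/C=C/C=C/CC=C | intermediate
26 | (2E,5S,6S,7R,8E,10E)-2,6-dimethyl-5,7-bis[(triethylsilyl)oxy]tetradeca-2,8,10,13-tetraenal | O=C/C(C)=C/C[C@H](O[Si](CC)(CC)CC)[C@H](C)[C@H](O[Si](CC)(CC)CC)/C=C/C=C/CC=C | intermediate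
27 | (1R,2R,4aS,5R,6S,7S,8aR)-1,6-dimethyl-2-(prop-2-en-1-yl)-5,7-bis[(triethylsilyl)oxy]-1,2,4a,5,6,7,8,8a-octahydronaphthalene-1-carbaldehyde | O=C[C@@]1(C)[C@@H]2C[C@H](O[Si](CC)(CC)CC)[C@H](C)[C@H](O[Si](CC)(CC)CC)[C@H]2C=C[C@H]1CC=C | intermediate
28 | tert-butyl 3-hydroxy-3-[(1R,2R,4aS,5R,6S,7S,8aR)-1,6-dimethyl-2-(prop-2-en-1-yl)-5,7-bis[(triethylsilyl)oxy]-1,2,4a,5,6,7,8,8a-octahydronaphthalen-1-yl]propanoate (carbinol epimers) | CC(C)(C)OC(=O)CC(O)[C@@]1(C)[C@@H]2C[C@H](O[Si](CC)(CC)CC)[C@H](C)[C@H](O[Si](CC)(CC)CC)[C@H]2C=C[C@H]1CC=C | intermediate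
29 | tert-butyl 3-[(1R,2R,4aS,5R,6S,7S,8aR)-1,6-dimethyl-2-(prop-2-en-1-yl)-5,7-bis[(triethylsilyl)oxy]-1,2,4a,5,6,7,8,8a-octahydronaphthalen-1-yl]-3-oxopropanoate | CC(C)(C)OC(=O)CC(=O)[C@@]1(C)[C@@H]2C[C@H](O[Si](CC)(CC)CC)[C@H](C)[C@H](O[Si](CC)(CC)CC)[C@H]2C=C[C@H]1CC=C | intermediate
30 | acylketene: 3-[the octahydronaphthalen-1-yl group of 29]-3-oxoprop-1-en-1-one | O=C=CC(=O)[C@@]1(C)[C@@H]2C[C@H](O[Si](CC)(CC)CC)[C@H](C)[C@H](O[Si](CC)(CC)CC)[C@H]2C=C[C@H]1CC=C | intermediate (not isolated)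
31 | methyl (1S,2R,5R)-5-ethyl-2,4-dimethyl-2-(prop-2-en-1-yl)-1-({3-oxo-3-[(1R,2R,4aS,5R,6S,7S,8aR)-1,6-dimethyl-2-(prop-2-en-1-yl)-5,7-bis[(triethylsilyl)oxy]-1,2,4a,5,6,7,8,8a-octahydronaphthalen-1-yl]propanoyl}oxy)cyclohex-3-ene-1-carboxylate | CC[C@@H]1C[C@@](OC(=O)CC(=O)[C@@]2(C)[C@@H]3C[C@H](O[Si](CC)(CC)CC)[C@H](C)[C@H](O[Si](CC)(CC)CC)[C@H]3C=C[C@H]2CC=C)(C(=O)OC)[C@](C)(CC=C)C=C1C | intermediate
32 | 12-membered (Z)-β-keto macrolactone: 31 with the two allyl termini joined as a cis CH2–CH=CH–CH2 bridge, methyl ester and both triethylsilyl ethers retained | CC[C@@H]1C[C@@]2(OC(=O)CC(=O)[C@@]3(C)[C@@H]4C[C@H](O[Si](CC)(CC)CC)[C@H](C)[C@H](O[Si](CC)(CC)CC)[C@H]4C=C[C@H]3C/C=C\C[C@]2(C)C=C1C)C(=O)OC | intermediate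
33 | bis(triethylsilyl) ether of the target at the two decalin hydroxyls (present as its tetrabutylammonium tetronate) | CC[C@@H]1C[C@]23OC(=O)/C(=C(\O)[C@@]4(C)[C@@H]5C[C@H](O[Si](CC)(CC)CC)[C@H](C)[C@H](O[Si](CC)(CC)CC)[C@H]5C=C[C@H]4C/C=C\C[C@]2(C)C=C1C)C3=O | intermediate (not isolated)
34 | CNP0259772.1 | CC[C@@H]1C[C@]23OC(=O)/C(=C(\O)[C@@]4(C)[C@@H]5C[C@H](O)[C@H](C)[C@H](O)[C@H]5C=C[C@H]4C/C=C\C[C@]2(C)C=C1C)C3=O | target

**Step count and risks**
Total steps: 23 (fragment A 7, fragment B 13, union and endgame 3).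
Longest linear sequence: 14 steps (8, 9, 12–20, 21, 22, 23).

Three steps most likely to fail:

Step 6 (the new enantioselective cycloaddition; the diene is hindered and the dienophile only moderately reactive). Fallback, setting out from 5 and 7 and coming back at 31: run the cycloaddition with achiral MeAlCl2 (1.1 equiv, CH2Cl2, −78 → −20 °C), a known way to obtain exo adducts from (Z)-substituted dienes and α-substituted acrylic dienophiles. This gives 8 together with its enantiomer methyl (1R,2S,5S)-1-(acetyloxy)-5-ethyl-2,4-dimethyl-2-(prop-2-en-1-yl)cyclohex-3-ene-1-carboxylate F1. Methanolysis as in step 7 gives 9 and its enantiomer methyl (1R,2S,5S)-5-ethyl-1-hydroxy-2,4-dimethyl-2-(prop-2-en-1-yl)cyclohex-3-ene-1-carboxylate F2. The racemate (2.5 equiv) is joined to enantiopure 29 under the conditions of step 21, which gives 31 and the diastereomeric β-keto ester of the (1R,2S,5S)-alcohol F3; chromatography gives pure 31. Resolution by diastereomer separation replaces catalyst control at the cost of half of the cheap fragment.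

Step 21 (intermolecular capture of the acylketene by a tertiary alcohol flanked by a quaternary carbon). Fallback, setting out from 9 and 27 and coming back at 31: form the hindered C–O bond first with a small acyl donor and make the C–C bond to the decalin afterwards. Bromoacetyl bromide (pyridine, DMAP, CH2Cl2, 0 °C) converts 9 into methyl (1S,2R,5R)-1-[(bromoacetyl)oxy]-5-ethyl-2,4-dimethyl-2-(prop-2-en-1-yl)cyclohex-3-ene-1-carboxylate F4. A Reformatsky reaction of F4 with aldehyde 27 (activated Zn, THF, 40 °C; dilute HCl work-up) gives the 3-hydroxy analogue of 31 F5 as carbinol epimers. Dess–Martin oxidation as in step 20 gives 31.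

Step 22 (Z-selectivity and ring strain in closing the 12-membered lactone). Fallback, setting out from 31 and coming back at 33: change the order so that the metathesis closes the 11-membered carbocycle under thermodynamic control, where the (Z)-alkene found in the natural product should be the less strained isomer. KOtBu (2.2 equiv, THF, 0 °C) effects the Dieckmann cyclisation of 31 to the open bis(triethylsilyl) 3-acyltetronic acid bearing two allyl groups F6. Ring-closing metathesis of F6 with second-generation Hoveyda–Grubbs catalyst RuCl2(H2IMes)(=CH-C6H4-2-OiPr) (H2IMes = 1,3-dimesitylimidazolin-2-ylidene; toluene, 2 mM, 80 °C) gives 33, and Bu4NF as in step 23 gives 34.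

**Further compounds**
F1 | step 6 | methyl (1R,2S,5S)-1-(acetyloxy)-5-ethyl-2,4-dimethyl-2-(prop-2-en-1-yl)cyclohex-3-ene-1-carboxylate | CC[C@H]1C[C@](OC(C)=O)(C(=O)OC)[C@@](C)(CC=C)C=C1C
F2 | step 6 | methyl (1R,2S,5S)-5-ethyl-1-hydroxy-2,4-dimethyl-2-(prop-2-en-1-yl)cyclohex-3-ene-1-carboxylate | CC[C@H]1C[C@](O)(C(=O)OC)[C@@](C)(CC=C)C=C1C
F3 | step 6 | diastereomer of 31 with the (1R,2S,5S)-cyclohexene half | CC[C@H]1C[C@](OC(=O)CC(=O)[C@@]2(C)[C@@H]3C[C@H](O[Si](CC)(CC)CC)[C@H](C)[C@H](O[Si](CC)(CC)CC)[C@H]3C=C[C@H]2CC=C)(C(=O)OC)[C@@](C)(CC=C)C=C1C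
F4 | step 21 | methyl (1S,2R,5R)-1-[(bromoacetyl)oxy]-5-ethyl-2,4-dimethyl-2-(prop-2-en-1-yl)cyclohex-3-ene-1-carboxylate | CC[C@@H]1C[C@@](OC(=O)CBr)(C(=O)OC)[C@](C)(CC=C)C=C1C
F5 | step 21 | 3-hydroxy analogue of 31 (β-hydroxy ester, carbinol epimers) | CC[C@@H]1C[C@@](OC(=O)CC(O)[C@@]2(C)[C@@H]3C[C@H](O[Si](CC)(CC)CC)[C@H](C)[C@H](O[Si](CC)(CC)CC)[C@H]3C=C[C@H]2CC=C)(C(=O)OC)[C@](C)(CC=C)C=C1C
F6 | step 22 | open bis(triethylsilyl) 3-acyltetronic acid bearing two allyl groups (Dieckmann product of 31) | CC[C@@H]1C[C@]2(OC(=O)/C(=C(\O)[C@@]3(C)[C@@H]4C[C@H](O[Si](CC)(CC)CC)[C@H](C)[C@H](O[Si](CC)(CC)CC)[C@H]4C=C[C@H]3CC=C)C2=O)[C@](C)(CC=C)C=C1C
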